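The C2-symmetric dodecaene is cut at both C11–C12 bonds into a central C10 tetraenyl diiodide and two copies of one ring A polyenylboronate. Everything rests on the C5–C6 bond of ring A. A palladium-catalysed 6-exo-dig cyclisation of an acyclic (Z)-alkenyl iodide onto the C6≡C7 alkyne, ended by hydride transfer from formate, closes the ring and fixes the exocyclic C6=C7 alkene in one operation. It exploits the arrangement at that alkene, C8 cis to quaternary C1 and H7 cis to C5, which is the signature of a syn addition of C5 and a metal. The precursor is an (S)-silyloxy (Z)-iodoalkene tethered through C2 and C1 to an (E)-enynoate.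

Key step: step 12

Remark: carotenoid numbering is used for atoms (ring A = C1–C6, chain C7–C15, primed numbers for the second half). In the reduction of 13 the (Z)-iodoalkenyl arm is assumed to behave as the larger ketone substituent.

Step 1
Reactants: 1 methyl 3,3-dimethylpent-4-enoate
Product: 2 N-methoxy-N,3,3-trimethylpent-4-enamide
Conditions: MeNH(OMe)·HCl, iPrMgCl, THF, −20 to 0 °C
Reagents that add atoms: N,O-dimethylhydroxylamine hydrochloride, CNOC.Cl
Why: Weinreb amide formation by magnesium amide aminolysis of the ester should be clean because the vinyl group is inert, and doing it first avoids volatile ester intermediates and an acidic alkyne C–H at this stage.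

Step 2
Reactants: 2 N-methoxy-N,3,3-trimethylpent-4-enamide
Product: 4 N-methoxy-N,3,3-trimethyl-4-oxobutanamide, via secondary ozonide 3 (not isolated)
Conditions: O3, CH2Cl2, −78 °C; then Me2S, −78 °C to rt
Reagents that add atoms: ozone, [O-][O+]=O
Why: Ozonolysis with reductive work-up cleaves the only C=C bond, and the aldehyde carries a quaternary α-carbon (future C1), so it can neither enolise nor self-condense.

Step 3
Reactants: 4 N-methoxy-N,3,3-trimethyl-4-oxobutanamide
Product: 5 N-methoxy-N,3,3-trimethylpent-4-ynamide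
Conditions: MeC(O)C(N2)P(O)(OMe)2, K2CO3, MeOH, 0 °C to rt
Reagents that add atoms: dimethyl (1-diazo-2-oxopropyl)phosphonate, CC(=O)C(=[N+]=[N-])P(=O)(OC)OC
Why: The Ohira–Bestmann variant of the Seyferth–Gilbert homologation turns the non-enolisable aldehyde into the terminal alkyne C6≡C7 under K2CO3/MeOH, which a Weinreb amide tolerates.

Step 4
Reactants: 6 diethyl methylmalonate
Product: 7 diethyl 2-(diiodomethyl)-2-methylpropanedioate
Conditions: NaH, CHI3, Et2O, reflux
Reagents that add atoms: iodoform, IC(I)I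
Why: Deprotonation and malonate C-alkylation by iodoform places the CHI2 group on the fully substituted carbon, a standard entry to β-iodomethacrylates.

Step 5
Reactants: 7 diethyl 2-(diiodomethyl)-2-methylpropanedioate
Product: 8 (E)-3-iodo-2-methylprop-2-enoic acid
Conditions: KOH, EtOH/H2O, reflux; then aq. HCl
Reagents that add atoms: potassium hydroxide, [K+].[OH-]
Why: Saponification followed by decarboxylative elimination of iodide (a Grob-type fragmentation) should give the E acid, with iodine trans to the carboxyl group, as the sterically preferred alkene.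

Step 6
Reactants: 8 (E)-3-iodo-2-methylprop-2-enoic acid
Product: 9 ethyl (E)-3-iodo-2-methylprop-2-enoate
Conditions: EtOH, cat. H2SO4, reflux
Reagents that add atoms: ethanol, CCO
Why: Fischer esterification leaves the alkenyl iodide and its E geometry untouched.

Step 7
Reactants: 5 N-methoxy-N,3,3-trimethylpent-4-ynamide; 9 ethyl (E)-3-iodo-2-methylprop-2-enoate
Product: 10 ethyl (E)-8-[methoxy(methyl)amino]-2,6,6-trimethyl-8-oxooct-2-en-4-ynoate
Conditions: Pd(PPh3)2Cl2 (3 mol %), CuI (6 mol %), Et3N, THF, rt
Reagents that add atoms: none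
Why: Sonogashira coupling forms C7–C8 with retention of the E geometry of the electron-poor alkenyl iodide, which adds oxidatively at room temperature, and the Weinreb amide is a spectator.

Step 8
Reactants: 10 ethyl (E)-8-[methoxy(methyl)amino]-2,6,6-trimethyl-8-oxooct-2-en-4-ynoate; 11 prop-1-yn-1-ylmagnesium bromide (1.3 equiv)
Product: 12 ethyl (E)-2,6,6-trimethyl-8-oxoundec-2-ene-4,9-diynoate
Conditions: THF, −20 to 0 °C; aq. NH4Cl
Reagents that add atoms: none
Why: In this Weinreb ketone synthesis the mild alkynyl Grignard reagent attacks the chelating N-methoxy amide much faster than the conjugated, α-branched ethyl ester, and the ketone is released only on quench, so neither over-addition nor ester attack is expected.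

Step 9
Reactants: 12 ethyl (E)-2,6,6-trimethyl-8-oxoundec-2-ene-4,9-diynoate
Product: 13 ethyl (2E,9Z)-10-iodo-2,6,6-trimethyl-8-oxoundeca-2,9-dien-4-ynoate
Conditions: NaI, AcOH, rt
Reagents that add atoms: sodium iodide, [Na+].[I-]
Why: Conjugate hydroiodination of the ynone (iodide at C5, anti protonation at C4) gives the Z β-iodoenone with iodine cis to C3, while the far less electrophilic, neopentyl-shielded enynoate alkyne should stay inert at room temperature.

Step 10
Reactants: 13 ethyl (2E,9Z)-10-iodo-2,6,6-trimethyl-8-oxoundeca-2,9-dien-4-ynoate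
Product: 14 ethyl (2E,8S,9Z)-8-hydroxy-10-iodo-2,6,6-trimethylundeca-2,9-dien-4-ynoate
Conditions: (R)-Me-CBS [(3aR)-1-methyl-3,3-diphenyltetrahydro-1H,3H-pyrrolo[1,2-c][1,3,2]oxazaborole] (10 mol %), BH3·SMe2, THF, −30 °C; MeOH
Reagents that add atoms: none
Why: In the Corey–Bakshi–Shibata reduction the ketone binds the catalyst boron through the lone pair anti to the bulkier (Z)-iodoalkenyl arm, so the R catalyst should deliver hydride to the face that gives the S carbinol (carotenoid C3), and catalysed 1,2-reduction outruns attack of borane on ester or alkyne.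

Step 11
Reactants: 14 ethyl (2E,8S,9Z)-8-hydroxy-10-iodo-2,6,6-trimethylundeca-2,9-dien-4-ynoate
Product: 15 ethyl (2E,8S,9Z)-8-(tert-butyldimethylsilyloxy)-10-iodo-2,6,6-trimethylundeca-2,9-dien-4-ynoate
Conditions: TBSCl, imidazole, DMF, rt
Reagents that add atoms: tert-butyldimethylsilyl chloride, CC(C)(C)[Si](C)(C)Cl
Why: Silyl ether formation shields the allylic alcohol from the later palladium, aluminium hydride, MnO2 and chromium reagents without touching the stereocentre.

Step 12
Reactants: 15 ethyl (2E,8S,9Z)-8-(tert-butyldimethylsilyloxy)-10-iodo-2,6,6-trimethylundeca-2,9-dien-4-ynoate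
Product: 16 ethyl (2E,4E)-4-[(4S)-4-(tert-butyldimethylsilyloxy)-2,6,6-trimethylcyclohex-2-en-1-ylidene]-2-methylbut-2-enoate
Conditions: Pd(OAc)2 (5 mol %), PPh3 (15 mol %), HCO2Na (1.5 equiv), degassed DMF, 70 °C
Reagents that add atoms: none
Why: Zerovalent palladium generated from Pd(OAc)2 and PPh3 inserts into the C5–I bond with retention, and the (Z)-alkenylpalladium adds syn across the tethered C6≡C7 triple bond, which makes the C5–C6 bond and leaves palladium on C7 cis to C5. Exchange of iodide for formate, loss of CO2 and C–H reductive elimination with retention then put hydrogen where palladium stood, so C8 ends cis to C1 (6E). The closest known reaction type is the reductive Heck-type cyclisation of aryl and alkenyl halides onto alkynes with hydride capture from formate. Ring A closes in the 6-exo-dig mode (ring atoms C5, C4, C3, C2, C1, C6), whereas a 7-endo closure would have to hold a strained alkenylpalladium inside the ring and should not compete. No stereocentre is created, the C3 silyloxy centre is a spectator, and the Z geometry of the iodide becomes the endocyclic C4=C5 alkene. The step needs ring closure to outrun direct reduction of the C5–Pd bond and needs the dienylpalladium to keep its geometry, which is secured by the C1 gem-dimethyl group folding the tether, by sparingly soluble HCO2Na keeping hydride supply low until the ring is closed, and by the absence of any accessible β-hydride elimination.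

Step 13
Reactants: 16 ethyl (2E,4E)-4-[(4S)-4-(tert-butyldimethylsilyloxy)-2,6,6-trimethylcyclohex-2-en-1-ylidene]-2-methylbut-2-enoate
Product: 17 (2E,4E)-4-[(4S)-4-(tert-butyldimethylsilyloxy)-2,6,6-trimethylcyclohex-2-en-1-ylidene]-2-methylbut-2-en-1-ol
Conditions: iBu2AlH (2.3 equiv), CH2Cl2, −78 °C; aq. Rochelle salt
Reagents that add atoms: none
Why: DIBAL-H reduction of the conjugated ester goes 1,2 to the allylic alcohol at low temperature and leaves the silyl ether and the triene geometry intact.

Step 14
Reactants: 17 (2E,4E)-4-[(4S)-4-(tert-butyldimethylsilyloxy)-2,6,6-trimethylcyclohex-2-en-1-ylidene]-2-methylbut-2-en-1-ol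
Product: 18 (2E,4E)-4-[(4S)-4-(tert-butyldimethylsilyloxy)-2,6,6-trimethylcyclohex-2-en-1-ylidene]-2-methylbut-2-enal
Conditions: MnO2, CH2Cl2, rt, dark
Reagents that add atoms: none
Why: MnO2 allylic oxidation is neutral and selective for the primary allylic alcohol, so the C6=C7 and C8=C9 alkenes should not isomerise.

Step 15
Reactants: 18 (2E,4E)-4-[(4S)-4-(tert-butyldimethylsilyloxy)-2,6,6-trimethylcyclohex-2-en-1-ylidene]-2-methylbut-2-enal
Product: 19 2-[(1E,3E,5E)-5-{(4S)-4-(tert-butyldimethylsilyloxy)-2,6,6-trimethylcyclohex-2-en-1-ylidene}-3-methylpenta-1,3-dien-1-yl]-4,4,5,5-tetramethyl-1,3,2-dioxaborolane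
Conditions: CrCl2 (8 equiv), Cl2CHBpin (2 equiv), LiI (4 equiv), THF, rt
Reagents that add atoms: 2-(dichloromethyl)-4,4,5,5-tetramethyl-1,3,2-dioxaborolane, ClC(Cl)B1OC(C)(C)C(C)(C)O1
Why: In the Takai-type boryl olefination the chromium carbenoid from Cl2CHBpin adds to the aldehyde and eliminates to the E C10=C11 alkenylboronate under essentially neutral conditions that spare the silyl ether and the triene.

Step 16
Reactants: 9 ethyl (E)-3-iodo-2-methylprop-2-enoate
Product: 20 (E)-3-iodo-2-methylprop-2-en-1-ol
Conditions: iBu2AlH (2.2 equiv), CH2Cl2, −78 °C; aq. Rochelle salt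
Reagents that add atoms: none
Why: DIBAL-H 1,2-reduction of the enoate keeps the C–I bond and the E geometry, so one iodomethacrylate serves both the end groups and the central unit.

Step 17
Reactants: 20 (E)-3-iodo-2-methylprop-2-en-1-ol
Product: 21 (E)-3-iodo-2-methylprop-2-enal
Conditions: MnO2, CH2Cl2, rt
Reagents that add atoms: none
Why: MnO2 allylic oxidation stops at the enal and does not affect the alkenyl iodide.

Step 18
Reactants: 21 (E)-3-iodo-2-methylprop-2-enal
Product: 22 (2E,4E)-5-iodo-4-methylpenta-2,4-dienal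
Conditions: Ph3P=CHCHO (1.05 equiv), toluene, 80 °C, dark
Reagents that add atoms: (triphenylphosphoranylidene)acetaldehyde, O=CC=P(c1ccccc1)(c1ccccc1)c1ccccc1
Why: Wittig olefination with the stabilised formylmethylene ylide is E-selective, and near-stoichiometric ylide limits a second homologation of the more conjugated, less electrophilic dienal.

Step 19
Reactants: 20 (E)-3-iodo-2-methylprop-2-en-1-ol
Product: 23 (E)-3-bromo-1-iodo-2-methylprop-1-ene
Conditions: PBr3, Et2O, 0 °C
Reagents that add atoms: phosphorus tribromide, BrP(Br)Br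
Why: SN2 bromination of the primary allylic alcohol through its phosphite ester proceeds without allylic transposition or loss of alkene geometry.

Step 20
Reactants: 23 (E)-3-bromo-1-iodo-2-methylprop-1-ene
Product: 24 diethyl [(E)-3-iodo-2-methylprop-2-en-1-yl]phosphonate
Conditions: P(OEt)3, neat, 110 °C
Reagents that add atoms: triethyl phosphite, CCOP(OCC)OCC
Why: The Michaelis–Arbuzov reaction takes place only at the allylic bromide because the sp2 C–I bond is inert to phosphite.

Step 21
Reactants: 24 diethyl [(E)-3-iodo-2-methylprop-2-en-1-yl]phosphonate; 22 (2E,4E)-5-iodo-4-methylpenta-2,4-dienal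
Product: 25 (1E,3E,5E,7E)-1,8-diiodo-2,7-dimethylocta-1,3,5,7-tetraene
Conditions: NaN(SiMe3)2, THF, −78 to 0 °C, dark
Reagents that add atoms: none
Why: Horner–Wadsworth–Emmons olefination of an allylic phosphonate with an enal is E-selective for the new C14'=C15' bond, and neither alkenyl iodide has a vicinal hydrogen for base-induced loss of HI.

Step 22
Reactants: 19 ring A polyenylboronate (2.2 equiv); 25 (1E,3E,5E,7E)-1,8-diiodo-2,7-dimethylocta-1,3,5,7-tetraene
Product: 26 (3S,3'S,6E,6'E,all-E)-3,3'-bis(tert-butyldimethylsilyloxy)-4',5'-didehydro-4,5'-retro-β,β-carotene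
Conditions: Pd(PPh3)4 (10 mol %), TlOEt, THF/H2O, rt, dark, argon
Reagents that add atoms: none
Why: The twofold Suzuki–Miyaura coupling forms C11–C12 and C11'–C12' with retention at all four sp2 termini, and the thallium base allows transmetalation at room temperature so the growing polyene sees no heat.

Step 23
Reactants: 26 (3S,3'S,6E,6'E,all-E)-3,3'-bis(tert-butyldimethylsilyloxy)-4',5'-didehydro-4,5'-retro-β,β-carotene
Product: 27 (3S,3'S,6E,6'E,all-E)-4',5'-didehydro-4,5'-retro-β,β-carotene-3,3'-diol (eschscholtzxanthin, CNP0349476.1)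
Conditions: Bu4NF, THF, 0 °C to rt, dark, argon
Reagents that add atoms: none
Why: Fluoride-induced desilylation cleaves only Si–O bonds under non-acidic conditions, which avoids ionisation of the polyene-conjugated allylic C3–O bonds and keeps both S centres.

Compound list

1 | methyl 3,3-dimethylpent-4-enoate | COC(=O)CC(C)(C)C=C | starting material
2 | N-methoxy-N,3,3-trimethylpent-4-enamide | CON(C)C(=O)CC(C)(C)C=C | intermediate
3 | N-methoxy-N,3-dimethyl-3-(1,2,4-trioxolan-3-yl)butanamide (secondary ozonide, not isolated) | CON(C)C(=O)CC(C)(C)C1OCOO1 | intermediate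
4 | N-methoxy-N,3,3-trimethyl-4-oxobutanamide | CON(C)C(=O)CC(C)(C)C=O | intermediate
5 | N-methoxy-N,3,3-trimethylpent-4-ynamide | CON(C)C(=O)CC(C)(C)C#C | intermediate
6 | diethyl methylmalonate | CCOC(=O)C(C)C(=O)OCC | starting material
7 | diethyl 2-(diiodomethyl)-2-methylpropanedioate | CCOC(=O)C(C)(C(I)I)C(=O)OCC | intermediate
8 | (E)-3-iodo-2-methylprop-2-enoic acid | OC(=O)/C(C)=C/I | intermediate
9 | ethyl (E)-3-iodo-2-methylprop-2-enoate | CCOC(=O)/C(C)=C/I | intermediate
10 | ethyl (E)-8-[methoxy(methyl)amino]-2,6,6-trimethyl-8-oxooct-2-en-4-ynoate | CCOC(=O)/C(C)=C/C#CC(C)(C)CC(=O)N(C)OC | intermediate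
11 | prop-1-yn-1-ylmagnesium bromide | CC#C[Mg]Br | starting material
12 | ethyl (E)-2,6,6-trimethyl-8-oxoundec-2-ene-4,9-diynoate | CCOC(=O)/C(C)=C/C#CC(C)(C)CC(=O)C#CC | intermediate
13 | ethyl (2E,9Z)-10-iodo-2,6,6-trimethyl-8-oxoundeca-2,9-dien-4-ynoate | CCOC(=O)/C(C)=C/C#CC(C)(C)CC(=O)/C=C(\I)C | intermediate
14 | ethyl (2E,8S,9Z)-8-hydroxy-10-iodo-2,6,6-trimethylundeca-2,9-dien-4-ynoate | I/C(C)=C\[C@@H](O)CC(C)(C)C#C/C=C(C)/C(=O)OCC | intermediate
15 | ethyl (2E,8S,9Z)-8-(tert-butyldimethylsilyloxy)-10-iodo-2,6,6-trimethylundeca-2,9-dien-4-ynoate | I/C(C)=C\[C@@H](O[Si](C)(C)C(C)(C)C)CC(C)(C)C#C/C=C(C)/C(=O)OCC | intermediate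
16 | ethyl (2E,4E)-4-[(4S)-4-(tert-butyldimethylsilyloxy)-2,6,6-trimethylcyclohex-2-en-1-ylidene]-2-methylbut-2-enoate | CC1=C[C@@H](O[Si](C)(C)C(C)(C)C)CC(C)(C)\C1=C/C=C(C)/C(=O)OCC | intermediate
17 | (2E,4E)-4-[(4S)-4-(tert-butyldimethylsilyloxy)-2,6,6-trimethylcyclohex-2-en-1-ylidene]-2-methylbut-2-en-1-ol | CC1=C[C@@H](O[Si](C)(C)C(C)(C)C)CC(C)(C)\C1=C/C=C(C)/CO | intermediate
18 | (2E,4E)-4-[(4S)-4-(tert-butyldimethylsilyloxy)-2,6,6-trimethylcyclohex-2-en-1-ylidene]-2-methylbut-2-enal | CC1=C[C@@H](O[Si](C)(C)C(C)(C)C)CC(C)(C)\C1=C/C=C(C)/C=O | intermediate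
19 | 2-[(1E,3E,5E)-5-{(4S)-4-(tert-butyldimethylsilyloxy)-2,6,6-trimethylcyclohex-2-en-1-ylidene}-3-methylpenta-1,3-dien-1-yl]-4,4,5,5-tetramethyl-1,3,2-dioxaborolane | CC1=C[C@@H](O[Si](C)(C)C(C)(C)C)CC(C)(C)\C1=C/C=C(C)/C=C/B2OC(C)(C)C(C)(C)O2 | intermediate
20 | (E)-3-iodo-2-methylprop-2-en-1-ol | OC/C(C)=C/I | intermediate
21 | (E)-3-iodo-2-methylprop-2-enal | O=C/C(C)=C/I | intermediate
22 | (2E,4E)-5-iodo-4-methylpenta-2,4-dienal | O=C/C=C/C(C)=C/I | intermediate
23 | (E)-3-bromo-1-iodo-2-methylprop-1-ene | BrC/C(C)=C/I | intermediate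
24 | diethyl [(E)-3-iodo-2-methylprop-2-en-1-yl]phosphonate | CCOP(=O)(OCC)C/C(C)=C/I | intermediate
25 | (1E,3E,5E,7E)-1,8-diiodo-2,7-dimethylocta-1,3,5,7-tetraene | I/C=C(C)/C=C/C=C/C(C)=C/I | intermediate
26 | (3S,3'S,6E,6'E,all-E)-3,3'-bis(tert-butyldimethylsilyloxy)-4',5'-didehydro-4,5'-retro-β,β-carotene | CC1=C[C@@H](O[Si](C)(C)C(C)(C)C)CC(C)(C)\C1=C/C=C(C)/C=C/C=C(C)/C=C/C=C/C(C)=C/C=C/C(C)=C/C=C1/C(C)=C[C@@H](O[Si](C)(C)C(C)(C)C)CC1(C)C | intermediate
27 | (3S,3'S,6E,6'E,all-E)-4',5'-didehydro-4,5'-retro-β,β-carotene-3,3'-diol (eschscholtzxanthin) | CC1=C[C@@H](O)CC(C)(C)\C1=C/C=C(C)/C=C/C=C(C)/C=C/C=C/C(C)=C/C=C/C(C)=C/C=C1/C(C)=C[C@@H](O)CC1(C)C | target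

Total step count: 23.
Longest linear sequence: 14 steps (steps 1–3, 7–15, 22, 23). The line from 6 through steps 4–6 is equally long.

Steps most likely to fail

Step 12. Bond formation at C6 takes place next to quaternary C1, so hydride transfer to the uncyclised C5 alkenylpalladium (plain deiodination) may compete with ring closure. Palladium hydride may also re-add to the product and erode the C6=C7 geometry. The fallback separates C–C bond formation from hydrogen delivery. It sets out from 15, which is cyclised in the absence of any hydride source by carbopalladation with boryl capture (Pd(OAc)2, PPh3, B2pin2, KOAc, 1,4-dioxane, 80 °C). This should give ethyl (2E,4E)-4-[(4S)-4-(tert-butyldimethylsilyloxy)-2,6,6-trimethylcyclohex-2-en-1-ylidene]-2-methyl-4-(4,4,5,5-tetramethyl-1,3,2-dioxaborolan-2-yl)but-2-enoate F1. Stereoretentive protodeborylation of the C7–B bond (AgF, THF/MeOH/H2O, rt, dark) then comes back to the route at 16.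

Step 10. Facial selectivity may be poor because the neopentyl-type C2 arm and the iodoalkenyl arm of 13 may not differ enough in size for the oxazaborolidine. The fallback moves the stereodefining event to the ynone, where discrimination between alkynyl and alkyl groups is electronic. It sets out from 12. Noyori transfer hydrogenation (RuCl(p-cymene)[(S,S)-TsDPEN], iPrOH, rt) should give ethyl (2E,8S)-8-hydroxy-2,6,6-trimethylundec-2-ene-4,9-diynoate F2. Hydroxyl-guided trans-hydrosilylation of the unhindered propargylic alkyne ([Cp*Ru(MeCN)3]PF6, Et3SiH, CH2Cl2, 0 °C) places silicon on the distal carbon and gives ethyl (2E,8S,9Z)-8-hydroxy-2,6,6-trimethyl-10-(triethylsilyl)undeca-2,9-dien-4-ynoate F3. Iododesilylation with retention (NIS, 2,6-lutidine, hexafluoroisopropanol, 0 °C) comes back to the route at 14 and replaces steps 9 and 10.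

Step 22. Protodeborylation of the electron-rich polyenylboronate in basic aqueous medium, stalling after the first coupling, or degradation of the diiodide may lower the efficiency of the double coupling. The fallback reverses the polarity and works without base. It sets out from 18 and 25. Takai iodo-olefination of 18 (CrCl2, CHI3, THF/dioxane, 0 °C) should give tert-butyl{[(1S,4E)-4-[(2E,4E)-5-iodo-3-methylpenta-2,4-dien-1-ylidene]-3,5,5-trimethylcyclohex-2-en-1-yl]oxy}dimethylsilane F4. Twofold iodine–lithium exchange of 25 and stannylation (t-BuLi, Et2O, −78 °C; Bu3SnCl) should give (1E,3E,5E,7E)-2,7-dimethyl-1,8-bis(tributylstannyl)octa-1,3,5,7-tetraene F5. A double Stille coupling of the two (Pd2(dba)3, AsPh3, NMP, rt, dark) comes back to the route at 26 and replaces steps 15 and 22.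

Further compounds

F1 | step 12 | ethyl (2E,4E)-4-[(4S)-4-(tert-butyldimethylsilyloxy)-2,6,6-trimethylcyclohex-2-en-1-ylidene]-2-methyl-4-(4,4,5,5-tetramethyl-1,3,2-dioxaborolan-2-yl)but-2-enoate | CC1=C[C@@H](O[Si](C)(C)C(C)(C)C)CC(C)(C)\C1=C(B2OC(C)(C)C(C)(C)O2)/C=C(C)/C(=O)OCC
F2 | step 10 | ethyl (2E,8S)-8-hydroxy-2,6,6-trimethylundec-2-ene-4,9-diynoate | CC#C[C@@H](O)CC(C)(C)C#C/C=C(C)/C(=O)OCC
F3 | step 10 | ethyl (2E,8S,9Z)-8-hydroxy-2,6,6-trimethyl-10-(triethylsilyl)undeca-2,9-dien-4-ynoate | CC[Si](CC)(CC)/C(C)=C\[C@@H](O)CC(C)(C)C#C/C=C(C)/C(=O)OCC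
F4 | step 22 | tert-butyl{[(1S,4E)-4-[(2E,4E)-5-iodo-3-methylpenta-2,4-dien-1-ylidene]-3,5,5-trimethylcyclohex-2-en-1-yl]oxy}dimethylsilane | CC1=C[C@@H](O[Si](C)(C)C(C)(C)C)CC(C)(C)\C1=C/C=C(C)/C=C/I
F5 | step 22 | (1E,3E,5E,7E)-2,7-dimethyl-1,8-bis(tributylstannyl)octa-1,3,5,7-tetraene | CCCC[Sn](CCCC)(CCCC)/C=C(C)/C=C/C=C/C(C)=C/[Sn](CCCC)(CCCC)CCCC
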